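The target is a p-terphenyl whose central benzene ring carries, on O2', O3', O5' and O6', four identical (2Z)-hex-2-enoyl chains, each closed at C4–C5 into a trans (4S,5S) oxirane ring; these eight carbons are the only stereocentres. All eight oxirane C–O bonds are therefore disconnected at once. The key step exploits the fact that each chain derives from a (2Z,4E)-dienoate whose distal E C4=C5 alkene is electron-rich while the Z C2=C3 alkene is ester-deactivated: one catalyst-controlled fourfold epoxidation closes the four rings and sets every centre. Its precursor is the achiral 4,4''-bis(silyloxy)-p-terphenyl-2',3',5',6'-tetrayl tetrakis[(2Z,4E)-hexa-2,4-dienoate].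

Key step: step 6

Remarks on the chemistry
- Structure check: in the target SMILES each methyl-bearing oxirane carbon (C5) and each chain-bearing oxirane carbon (C4) is S, every oxirane is trans and every enoate is 2Z. The tetradienoate 12 and its tetraepoxide 13 are consistent with this and need no correction.
- Stoichiometry: benzyl alcohol 6 enters step 2 twice, boronic acid 8 enters step 3 twice and acid 4 enters step 5 four times. The Reactants line gives the number of equivalents, and the molecules beyond the first are entered again under "Reagents that add atoms", because their atoms end up in the product. Step 6 consumes four molecules of KHSO5, one oxygen atom being taken from each.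
- Design choice: the central ring is carried as a bis(benzyloxy)quinone. Hydrogenation then reduces the quinone and removes both benzyl groups under neutral conditions. Hydroxide cleavage of an alkoxyquinone would also strip the aryl silyl ethers.
- Design choice: the tetrabromoquinone is used because its C–Br bonds should couple more readily than C–Cl bonds.
- Design choice: the epoxidation is run near pH 8 with excess ketone, because four aryl esters would not be expected to tolerate the more basic catalytic protocol.
- Assumption: the sense of induction known for trans-disubstituted alkenes (the D-fructose-derived ketone gives R,R epoxides) is taken to hold for the 4E alkene of a (2Z,4E)-dienoate, so the L-series ketone is used for (4S,5S).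

Step 1
Reactants: 1 (E)-crotonaldehyde; 2 methyl bis(2,2,2-trifluoroethyl)phosphonoacetate
Product: 4 (2Z,4E)-hexa-2,4-dienoic acid, via methyl (2Z,4E)-hexa-2,4-dienoate 3 (not isolated)
Conditions: KN(SiMe3)2, 18-crown-6, THF, −78 °C; then LiOH, H2O–MeOH, 0 °C to rt; 1 M HCl to pH 3 at 0 °C
Reagents that add atoms: lithium hydroxide, [Li+].[OH-]
Why: Still–Gennari olefination, in which the electron-poor phosphonate anion adds to the enal and the adduct collapses under kinetic control to the 2Z enoate while the 4E alkene is untouched; saponification of the crude ester in the same flask avoids isolating a volatile diene, and no stereocentre is formed.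

Step 2
Reactants: 5 bromanil (2,3,5,6-tetrabromo-1,4-benzoquinone); 6 benzyl alcohol (2 equiv)
Product: 7 2,5-bis(benzyloxy)-3,6-dibromo-1,4-benzoquinone
Conditions: 6 (2 equiv), NaH (2 equiv), THF, 0 °C, to form NaOBn; added slowly to 5 in THF, −30 to 0 °C
Reagents that add atoms: benzyl alcohol 6 (the second equivalent), OCc1ccccc1
Why: Twofold addition–elimination of benzyloxide on a tetrahaloquinone; the first benzyloxy group at C2 donates through C2=C3 into the C4 carbonyl as a vinylogous ester, so the second alkoxide adds at C5, the carbon conjugated to the still electrophilic C1 carbonyl, and the 2,5-dialkoxy-3,6-dibromo pattern should result, as it does with methoxide.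

Step 3
Reactants: 7 2,5-bis(benzyloxy)-3,6-dibromo-1,4-benzoquinone; 8 [4-(tert-butyldimethylsilyloxy)phenyl]boronic acid (2 equiv)
Product: 9 2,5-bis(benzyloxy)-3,6-bis[4-(tert-butyldimethylsilyloxy)phenyl]-1,4-benzoquinone
Conditions: Pd(dppf)Cl2 (5 mol %, dppf = 1,1'-bis(diphenylphosphino)ferrocene), anhydrous K3PO4, 1,4-dioxane, 85 °C, argon; 8 charged in slight excess
Reagents that add atoms: [4-(tert-butyldimethylsilyloxy)phenyl]boronic acid 8 (the second equivalent), CC(C)(C)[Si](C)(C)Oc1ccc(B(O)O)cc1
Why: Double Suzuki–Miyaura coupling, in which the two quinone C–Br bonds behave as vinylogous acyl bromides and add readily to zerovalent palladium, each then taking one aryl group from one molecule of 8, while the anhydrous phosphate base spares the aryl silyl ethers and the benzyl vinylogous esters.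

Step 4
Reactants: 9 2,5-bis(benzyloxy)-3,6-bis[4-(tert-butyldimethylsilyloxy)phenyl]-1,4-benzoquinone
Product: 11 4,4''-bis(tert-butyldimethylsilyloxy)-p-terphenyl-2',3',5',6'-tetraol, via bis(benzyloxy)hydroquinone 10 (not isolated)
Conditions: H2 (1 atm), Pd/C (10 %), EtOAc–THF, rt; filtration under argon, used at once
Reagents that add atoms: none
Why: Catalytic hydrogenation first reduces the quinone to the hydroquinone and then cleaves both O-benzyl groups by hydrogenolysis, a neutral one-flask operation that leaves the aryl silyl ethers intact; the air-sensitive tetraol is kept under argon.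

Step 5
Reactants: 11 4,4''-bis(tert-butyldimethylsilyloxy)-p-terphenyl-2',3',5',6'-tetraol; 4 (2Z,4E)-hexa-2,4-dienoic acid (4 equiv)
Product: 12 4,4''-bis(tert-butyldimethylsilyloxy)-p-terphenyl-2',3',5',6'-tetrayl tetrakis[(2Z,4E)-hexa-2,4-dienoate]
Conditions: N,N'-diisopropylcarbodiimide, 4-dimethylaminopyridine (cat.), CH2Cl2, 0 °C to rt, argon, dark; acid 4 charged in modest excess over the four equivalents consumed
Reagents that add atoms: (2Z,4E)-hexa-2,4-dienoic acid 4 (the three further equivalents), C/C=C/C=C\C(=O)O.C/C=C/C=C\C(=O)O.C/C=C/C=C\C(=O)O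
Why: Fourfold Steglich esterification, each of the four phenolic hydroxyls taking one acyl group from one carbodiimide-activated molecule of 4, run cold with little nucleophilic catalyst and without light so that the 2Z geometry should be retained; no stereocentre is formed.

Step 6
Reactants: 12 4,4''-bis(tert-butyldimethylsilyloxy)-p-terphenyl-2',3',5',6'-tetrayl tetrakis[(2Z,4E)-hexa-2,4-dienoate]
Product: 13 4,4''-bis(tert-butyldimethylsilyloxy)-p-terphenyl-2',3',5',6'-tetrayl tetrakis{(2Z)-3-[(2S,3S)-3-methyloxiran-2-yl]prop-2-enoate}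
Conditions: L-series ketone 1,2:4,5-di-O-isopropylidene-β-L-erythro-2,3-hexodiulo-2,6-pyranose (about 2 equiv per alkene, in portions), KHSO5 (as 2KHSO5·KHSO4·K2SO4, in excess over the 4 equiv consumed), NaHCO3, Bu4NHSO4 (cat.), MeCN–CH2(OMe)2–aqueous Na2H2EDTA, pH about 8, 0 °C
Reagents that add atoms: potassium peroxymonosulfate (KHSO5, four molecules consumed, one oxygen atom from each), [K+].[O-]S(=O)(=O)OO
Why: KHSO5 converts the ketone into a chiral dioxirane, which passes one oxygen atom to each C4=C5 alkene through a spiro transition state; the closest known reaction is the Shi epoxidation of conjugated dienoates at the alkene remote from the ester. Each of the four oxirane rings closes by concerted [2+1] oxygen-atom addition, both C–O bonds forming on the same face in one event, so the E geometry is copied into a trans epoxide. C4 and C5 of every chain are set by the catalyst alone: the D-fructose-derived ketone gives (R,R) epoxides from trans-disubstituted alkenes, so its L-series enantiomer should give (4S,5S), and since the substrate is achiral and the chains are remote there is no matched or mismatched case. Site selectivity between the two alkenes of each dienoate is needed and is secured by the ester, which deactivates the conjugated Z C2=C3 bond towards the electrophilic oxidant. Chemoselectivity over the four aryl esters and the two aryl silyl ethers is secured by working near pH 8 at 0 °C with the ketone in excess. The four events are independent, so the reaction is driven to full conversion and any isomer carrying one wrong-face epoxide is a diastereomer that should be removable by chromatography.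

Step 7
Reactants: 13 4,4''-bis(tert-butyldimethylsilyloxy)-p-terphenyl-2',3',5',6'-tetrayl tetrakis{(2Z)-3-[(2S,3S)-3-methyloxiran-2-yl]prop-2-enoate}
Product: 14 4,4''-dihydroxy-p-terphenyl-2',3',5',6'-tetrayl tetrakis{(2Z)-3-[(2S,3S)-3-methyloxiran-2-yl]prop-2-enoate} (CNP0249571.1)
Conditions: Bu4NF, AcOH (1:1), THF, 0 °C
Reagents that add atoms: none
Why: Fluoride-mediated cleavage of the two aryl silyl ethers (Si–F bond formation with a phenoxide leaving group) is fast at 0 °C, and the acetic acid buffer protonates the phenoxide at once so that acyl transfer from the aryl esters and epoxide opening should not compete; the eight stereocentres are not touched.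

Compound list
1 | (E)-crotonaldehyde | C/C=C/C=O | starting material
2 | methyl bis(2,2,2-trifluoroethyl)phosphonoacetate | COC(=O)CP(=O)(OCC(F)(F)F)OCC(F)(F)F | starting material
3 | methyl (2Z,4E)-hexa-2,4-dienoate | C/C=C/C=C\C(=O)OC | intermediate (not isolated)
4 | (2Z,4E)-hexa-2,4-dienoic acid | C/C=C/C=C\C(=O)O | intermediate
5 | bromanil (2,3,5,6-tetrabromo-1,4-benzoquinone) | O=C1C(Br)=C(Br)C(=O)C(Br)=C1Br | starting material
6 | benzyl alcohol | OCc1ccccc1 | starting material
7 | 2,5-bis(benzyloxy)-3,6-dibromo-1,4-benzoquinone | O=C1C(Br)=C(OCc2ccccc2)C(=O)C(Br)=C1OCc1ccccc1 | intermediate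
8 | [4-(tert-butyldimethylsilyloxy)phenyl]boronic acid | CC(C)(C)[Si](C)(C)Oc1ccc(B(O)O)cc1 | starting material
9 | 2,5-bis(benzyloxy)-3,6-bis[4-(tert-butyldimethylsilyloxy)phenyl]-1,4-benzoquinone | O=C1C(-c2ccc(O[Si](C)(C)C(C)(C)C)cc2)=C(OCc2ccccc2)C(=O)C(-c2ccc(O[Si](C)(C)C(C)(C)C)cc2)=C1OCc1ccccc1 | intermediate
10 | 3',6'-bis(benzyloxy)-4,4''-bis(tert-butyldimethylsilyloxy)-p-terphenyl-2',5'-diol | Oc1c(OCc2ccccc2)c(-c2ccc(O[Si](C)(C)C(C)(C)C)cc2)c(O)c(OCc2ccccc2)c1-c1ccc(O[Si](C)(C)C(C)(C)C)cc1 | intermediate (not isolated)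
11 | 4,4''-bis(tert-butyldimethylsilyloxy)-p-terphenyl-2',3',5',6'-tetraol | Oc1c(O)c(-c2ccc(O[Si](C)(C)C(C)(C)C)cc2)c(O)c(O)c1-c1ccc(O[Si](C)(C)C(C)(C)C)cc1 | intermediate
12 | 4,4''-bis(tert-butyldimethylsilyloxy)-p-terphenyl-2',3',5',6'-tetrayl tetrakis[(2Z,4E)-hexa-2,4-dienoate] | C/C=C/C=C\C(=O)Oc1c(OC(=O)/C=C\C=C\C)c(-c2ccc(O[Si](C)(C)C(C)(C)C)cc2)c(OC(=O)/C=C\C=C\C)c(OC(=O)/C=C\C=C\C)c1-c1ccc(O[Si](C)(C)C(C)(C)C)cc1 | intermediate
13 | 4,4''-bis(tert-butyldimethylsilyloxy)-p-terphenyl-2',3',5',6'-tetrayl tetrakis{(2Z)-3-[(2S,3S)-3-methyloxiran-2-yl]prop-2-enoate} | C[C@@H]1O[C@H]1/C=C\C(=O)Oc1c(OC(=O)/C=C\[C@@H]2O[C@H]2C)c(-c2ccc(O[Si](C)(C)C(C)(C)C)cc2)c(OC(=O)/C=C\[C@@H]2O[C@H]2C)c(OC(=O)/C=C\[C@@H]2O[C@H]2C)c1-c1ccc(O[Si](C)(C)C(C)(C)C)cc1 | intermediate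
14 | 4,4''-dihydroxy-p-terphenyl-2',3',5',6'-tetrayl tetrakis{(2Z)-3-[(2S,3S)-3-methyloxiran-2-yl]prop-2-enoate} (CNP0249571.1) | C[C@@H]1O[C@H]1/C=C\C(=O)Oc1c(OC(=O)/C=C\[C@@H]2O[C@H]2C)c(-c2ccc(O)cc2)c(OC(=O)/C=C\[C@@H]2O[C@H]2C)c(OC(=O)/C=C\[C@@H]2O[C@H]2C)c1-c1ccc(O)cc1 | target

Total step count: 7.
Longest linear sequence: 6 steps (steps 2, 3, 4, 5, 6 and 7, from bromanil 5 to target 14).

Steps most likely to fail

Step 6 (key step). Facial selectivity that is high but not perfect at each alkene is multiplied over four independent sites, so isomers with one wrong-face epoxide may build up. A slow fourth epoxidation or aryl ester cleavage by the aqueous oxidant may also erode material. The fallback sets the epoxide on a small fragment by a different asymmetric method and then attaches four copies, bypassing 12. It starts from (E)-crotonaldehyde 1. Luche reduction (NaBH4, CeCl3·7H2O, MeOH, 0 °C) should give (E)-but-2-en-1-ol F1. Sharpless asymmetric epoxidation (Ti(OiPr)4, L-(+)-diethyl tartrate, t-BuOOH, 4 Å sieves, CH2Cl2, −20 °C) should give [(2S,3S)-3-methyloxiran-2-yl]methanol F2. Oxidation (PhI(OAc)2, catalytic TEMPO, CH2Cl2) should give (2R,3S)-3-methyloxirane-2-carbaldehyde F3, which is taken in solution into a Still–Gennari olefination with phosphonate 2 to give methyl (2Z)-3-[(2S,3S)-3-methyloxiran-2-yl]prop-2-enoate F4. Anhydrous ester cleavage with KOSiMe3 in THF should give potassium (2Z)-3-[(2S,3S)-3-methyloxiran-2-yl]prop-2-enoate F5 without exposing the free acid, which is prone to lactonise. Under Yamaguchi conditions the salt is converted with 2,4,6-trichlorobenzoyl chloride into 2,4,6-trichlorobenzoic (2Z)-3-[(2S,3S)-3-methyloxiran-2-yl]prop-2-enoic anhydride F6 (used in situ). Four equivalents of this anhydride acylate tetraol 11 (catalytic 4-dimethylaminopyridine, toluene, 0 °C) and the route is rejoined at 13.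

Step 5. The 2Z geometry may be lost in the activated dienoyl unit, either by reversible addition of the nucleophilic catalyst or by vinylketene formation through the acidic C6 methyl group. Acylation of four flanked hydroxyls may also stop short, and the tetraol may reoxidise. The fallback forms the C3–C4 bond only after the esters exist. Tetraol 11 is acylated with four equivalents of commercial (Z)-3-iodoacrylic acid, a small acid with no γ-hydrogens (N,N'-diisopropylcarbodiimide, catalytic 4-dimethylaminopyridine, CH2Cl2, −10 °C). This should give 4,4''-bis(tert-butyldimethylsilyloxy)-p-terphenyl-2',3',5',6'-tetrayl tetrakis[(2Z)-3-iodoprop-2-enoate] F7. A fourfold Stille coupling with tributyl[(1E)-prop-1-en-1-yl]stannane (Pd2(dba)3, AsPh3, N-methylpyrrolidone, rt) proceeds with retention at both alkenyl partners under neutral conditions and returns to the route at 12.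

Step 7. Prolonged contact with fluoride may cause acyl transfer to the freed phenoxide, ester cleavage or opening of the vinyl epoxides. The fallback moves the slow fluoride step in front of the epoxidation and finishes with a much more labile silyl group. From 12, Bu4NF/AcOH in THF should give 4,4''-dihydroxy-p-terphenyl-2',3',5',6'-tetrayl tetrakis[(2Z,4E)-hexa-2,4-dienoate] F8 while no epoxide is yet present. Et3SiCl and imidazole in CH2Cl2 should give 4,4''-bis(triethylsilyloxy)-p-terphenyl-2',3',5',6'-tetrayl tetrakis[(2Z,4E)-hexa-2,4-dienoate] F9. The epoxidation of step 6, applied unchanged, should give 4,4''-bis(triethylsilyloxy)-p-terphenyl-2',3',5',6'-tetrayl tetrakis{(2Z)-3-[(2S,3S)-3-methyloxiran-2-yl]prop-2-enoate} F10. Its aryl triethylsilyl ethers should fall within minutes to pyridine-buffered HF·pyridine in THF at −20 °C, a brief non-basic treatment that arrives at 14.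

Further compounds
F1 | step 6 | (E)-but-2-en-1-ol | C/C=C/CO
F2 | step 6 | [(2S,3S)-3-methyloxiran-2-yl]methanol | C[C@@H]1O[C@H]1CO
F3 | step 6 | (2R,3S)-3-methyloxirane-2-carbaldehyde | C[C@@H]1O[C@H]1C=O
F4 | step 6 | methyl (2Z)-3-[(2S,3S)-3-methyloxiran-2-yl]prop-2-enoate | C[C@@H]1O[C@H]1/C=C\C(=O)OC
F5 | step 6 | potassium (2Z)-3-[(2S,3S)-3-methyloxiran-2-yl]prop-2-enoate | C[C@@H]1O[C@H]1/C=C\C(=O)[O-].[K+]
F6 | step 6 | 2,4,6-trichlorobenzoic (2Z)-3-[(2S,3S)-3-methyloxiran-2-yl]prop-2-enoic anhydride | C[C@@H]1O[C@H]1/C=C\C(=O)OC(=O)c1c(Cl)cc(Cl)cc1Cl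
F7 | step 5 | 4,4''-bis(tert-butyldimethylsilyloxy)-p-terphenyl-2',3',5',6'-tetrayl tetrakis[(2Z)-3-iodoprop-2-enoate] | I/C=C\C(=O)Oc1c(OC(=O)/C=C\I)c(-c2ccc(O[Si](C)(C)C(C)(C)C)cc2)c(OC(=O)/C=C\I)c(OC(=O)/C=C\I)c1-c1ccc(O[Si](C)(C)C(C)(C)C)cc1
F8 | step 7 | 4,4''-dihydroxy-p-terphenyl-2',3',5',6'-tetrayl tetrakis[(2Z,4E)-hexa-2,4-dienoate] | C/C=C/C=C\C(=O)Oc1c(OC(=O)/C=C\C=C\C)c(-c2ccc(O)cc2)c(OC(=O)/C=C\C=C\C)c(OC(=O)/C=C\C=C\C)c1-c1ccc(O)cc1
F9 | step 7 | 4,4''-bis(triethylsilyloxy)-p-terphenyl-2',3',5',6'-tetrayl tetrakis[(2Z,4E)-hexa-2,4-dienoate] | C/C=C/C=C\C(=O)Oc1c(OC(=O)/C=C\C=C\C)c(-c2ccc(O[Si](CC)(CC)CC)cc2)c(OC(=O)/C=C\C=C\C)c(OC(=O)/C=C\C=C\C)c1-c1ccc(O[Si](CC)(CC)CC)cc1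
F10 | step 7 | 4,4''-bis(triethylsilyloxy)-p-terphenyl-2',3',5',6'-tetrayl tetrakis{(2Z)-3-[(2S,3S)-3-methyloxiran-2-yl]prop-2-enoate} | C[C@@H]1O[C@H]1/C=C\C(=O)Oc1c(OC(=O)/C=C\[C@@H]2O[C@H]2C)c(-c2ccc(O[Si](CC)(CC)CC)cc2)c(OC(=O)/C=C\[C@@H]2O[C@H]2C)c(OC(=O)/C=C\[C@@H]2O[C@H]2C)c1-c1ccc(O[Si](CC)(CC)CC)cc1
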